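**Retrosynthetic overview** (backbone numbered C1–C24 as in squalene, C1 = CH2 of the left isopropenyl group)
1. The oxirane C–O bonds are the key bonds: Sharpless epoxidation of the (2Z)-allylic alcohol 15 (C12–OH) sets C10 and C11; the oxirane is the only ring (step 7) and is formed before the last C–C bond.
2. C12–C13: the epoxy alcohol becomes a primary triflate that alkylates the allylbarium reagent of the right half (proposed new step).
3. Left half: C9–C10 by B-alkyl Suzuki coupling with (Z)-3-iodobut-2-en-1-ol; C6–C7 (sets C7) by copper-catalysed SN2′ alkenylation of crotyl phosphate; C3–C4 (sets C3) by copper-catalysed SN2′ alkylation of tiglyl chloride.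
4. Right half: (2E,6E)-farnesyl acetate, SeO2 oxidation of the terminal E-methyl, chloride, copper-catalysed SN2′ methylation (sets C22), allylic chloride.

Assumption: in steps 2, 4 and 10 the ligand antipode is the one that gives the drawn configuration (the same antipode of L1 should serve steps 2 and 10, because methyl and chain exchange roles as nucleophile and γ-substituent); this is checked on the first batch and the other antipode is used if the sense is reversed.

**Route**

Step 1
Reactants: 1 (E)-2-methylbut-2-en-1-ol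
Product: 2 (E)-1-chloro-2-methylbut-2-ene
Conditions: NCS, Me2S, CH2Cl2, −20 to 0 °C
Reagents that add atoms: N-chlorosuccinimide, O=C1CCC(=O)N1Cl
Why: Corey–Kim chlorination turns the primary allylic alcohol into the chloride by SN2 displacement of an alkoxysulfonium salt, so the E-trisubstituted olefin is neither transposed nor isomerised.

Step 2
Reactants: 2 (E)-1-chloro-2-methylbut-2-ene; 3 (4-bromobut-1-yn-1-yl)trimethylsilane
Product: 6 (3R)-2,3-dimethylhept-1-en-6-yne, via Grignard reagent 4 (not isolated), via silylalkyne 5 (not isolated)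
Conditions: 3, Mg, Et2O, rt; then 2, copper thiophene-2-carboxylate Cu(O2CC4H3S) (3 mol %), phosphoramidite L1 (biphenol/bis[1-(2-methoxyphenyl)ethyl]amine type, 3.3 mol %), CH2Cl2, −78 °C; then K2CO3, MeOH, rt
Reagents that add atoms: none
Why: Copper-catalysed asymmetric allylic alkylation (SN2′) of the β-substituted allylic chloride delivers the primary alkyl Grignard reagent to the γ-carbon under phosphoramidite control, which creates the C3 stereocentre (R) and the isopropenyl group together, and carbonate methanolysis then frees the terminal alkyne.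

Step 3
Reactants: 7 (E)-but-2-en-1-ol
Product: 8 diethyl (E)-but-2-en-1-yl phosphate
Conditions: ClP(O)(OEt)2, Et3N, DMAP (cat.), CH2Cl2, 0 °C to rt
Reagents that add atoms: diethyl chlorophosphate, CCOP(=O)(Cl)OCC
Why: O-Phosphorylation of the allylic alcohol installs the leaving group needed for the copper-catalysed SN2′ step without touching the E-olefin.

Step 4
Reactants: 6 (3R)-2,3-dimethylhept-1-en-6-yne; 8 diethyl (E)-but-2-en-1-yl phosphate
Product: 10 (3R,7R)-2,3,7-trimethyl-6-methylidenenona-1,8-diene, via alkenylalane 9 (not isolated)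
Conditions: iBu2AlH, Ni(dppp)Cl2 (3 mol %), THF, 0 to 22 °C; then 8, CuCl2·2H2O (2 mol %), chiral sulfonate-bearing imidazolinium salt L2 (1 mol %), THF, −15 °C
Reagents that add atoms: none
Why: Nickel-catalysed α-selective hydroalumination puts aluminium on the internal alkyne carbon, and NHC–copper-catalysed enantioselective allylic substitution (SN2′) of the crotyl phosphate by this 1,1-disubstituted alkenyl group forms C6–C7 and sets the C7 methyl stereocentre (R) by catalyst-controlled attack on one face of the allyl unit.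

Step 5
Reactants: 11 but-2-yn-1-ol
Product: 13 (Z)-3-iodobut-2-en-1-ol, via vinylalanate 12 (not isolated)
Conditions: NaAlH2(OCH2CH2OMe)2, THF, 0 °C to rt; then I2, −78 °C to rt
Reagents that add atoms: iodine, II
Why: Hydroxyl-directed trans-hydroalumination places aluminium on C3 cis to the carbinol in a five-membered alanate, and iodinolysis with retention gives the Z-vinyl iodide.

Step 6
Reactants: 10 (3R,7R)-2,3,7-trimethyl-6-methylidenenona-1,8-diene; 13 (Z)-3-iodobut-2-en-1-ol
Product: 15 (2Z,6R,10R)-3,6,10,11-tetramethyl-7-methylidenedodeca-2,11-dien-1-ol, via alkylborane 14 (not isolated)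
Conditions: disiamylborane (from BH3·SMe2 and 2-methylbut-2-ene), THF, 0 °C; then 13, Pd(dppf)Cl2 (5 mol %), 3 M aq NaOH, THF, 50 °C
Reagents that add atoms: none
Why: Disiamylborane hydroborates the monosubstituted vinyl group (anti-Markovnikov) much faster than the two hindered 1,1-disubstituted olefins, and B-alkyl Suzuki–Miyaura coupling transfers the primary alkyl group to the vinyl iodide with retention, which fixes the Z geometry (C9 cis to C12).

Step 7
Reactants: 15 (2Z,6R,10R)-3,6,10,11-tetramethyl-7-methylidenedodeca-2,11-dien-1-ol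
Product: 16 [(2R,3S)-3-methyl-3-[(3R,7R)-3,7,8-trimethyl-4-methylidenenon-8-en-1-yl]oxiran-2-yl]methanol
Conditions: Ti(OiPr)4 (10 mol %), D-(−)-diethyl tartrate (14 mol %), t-BuOOH, 4 Å molecular sieves, CH2Cl2, −20 °C
Reagents that add atoms: tert-butyl hydroperoxide, CC(C)(C)OO
Why: Sharpless asymmetric epoxidation delivers oxygen only to the olefin of the titanium-bound allylic alcohol, and D-(−)-tartrate gives the (2R,3S)-epoxy alcohol from the Z-olefin, i.e. C10 (S) and C11 (R) with the two chains cis on the oxirane.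

Step 8
Reactants: 17 (2E,6E)-3,7,11-trimethyldodeca-2,6,10-trien-1-yl acetate
Product: 18 (2E,6E,10E)-12-hydroxy-3,7,11-trimethyldodeca-2,6,10-trien-1-yl acetate
Conditions: SeO2 (10 mol %), t-BuOOH, salicylic acid (10 mol %), CH2Cl2, rt
Reagents that add atoms: tert-butyl hydroperoxide, CC(C)(C)OO
Why: Selenium dioxide allylic oxidation (ene reaction then [2,3]-sigmatropic shift) is selective for the E-methyl group of the terminal, most electron-rich trisubstituted olefin and leaves the allylic acetate end untouched.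

Step 9
Reactants: 18 (2E,6E,10E)-12-hydroxy-3,7,11-trimethyldodeca-2,6,10-trien-1-yl acetate
Product: 19 (2E,6E,10E)-12-chloro-3,7,11-trimethyldodeca-2,6,10-trien-1-yl acetate
Conditions: NCS, Me2S, CH2Cl2, −20 to 0 °C
Reagents that add atoms: N-chlorosuccinimide, O=C1CCC(=O)N1Cl
Why: Corey–Kim chlorination gives the primary allylic chloride by SN2 without allylic transposition and tolerates the acetate.

Step 10
Reactants: 19 (2E,6E,10E)-12-chloro-3,7,11-trimethyldodeca-2,6,10-trien-1-yl acetate
Product: 21 (2E,6E,10S)-3,7,10,11-tetramethyldodeca-2,6,11-trien-1-ol, via acetate 20 (not isolated)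
Conditions: MeMgBr (1.2 equiv, slow addition), copper thiophene-2-carboxylate Cu(O2CC4H3S) (3 mol %), phosphoramidite L1 (3.3 mol %), CH2Cl2, −78 °C; then K2CO3, MeOH, rt
Reagents that add atoms: methylmagnesium bromide, C[Mg]Br
Why: Copper-catalysed asymmetric allylic alkylation (SN2′) adds methyl to the γ-carbon with transposition of the double bond, which sets C22 (S) and the isopropenyl terminus, and methanolysis then removes the acetate.

Step 11
Reactants: 21 (2E,6E,10S)-3,7,10,11-tetramethyldodeca-2,6,11-trien-1-ol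
Product: 22 (3S,6E,10E)-12-chloro-2,3,6,10-tetramethyldodeca-1,6,10-triene
Conditions: NCS, Me2S, CH2Cl2, −20 to 0 °C
Reagents that add atoms: N-chlorosuccinimide, O=C1CCC(=O)N1Cl
Why: Corey–Kim chlorination gives the farnesyl-type primary chloride with the 2E geometry intact, as required for generation of the allylbarium reagent.

Step 12
Reactants: 16 [(2R,3S)-3-methyl-3-[(3R,7R)-3,7,8-trimethyl-4-methylidenenon-8-en-1-yl]oxiran-2-yl]methanol; 22 (3S,6E,10E)-12-chloro-2,3,6,10-tetramethyldodeca-1,6,10-triene
Product: 26 (2S,3R)-2-methyl-3-[(3E,7E,11S)-4,8,11,12-tetramethyltrideca-3,7,12-trien-1-yl]-2-[(3R,7R)-3,7,8-trimethyl-4-methylidenenon-8-en-1-yl]oxirane, via lithium alkoxide 23 (not isolated), via epoxy triflate 24 (not isolated), via allylbarium chloride 25 (not isolated)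
Conditions: 16, n-BuLi, Et2O, −78 °C, then Tf2O (0.98 equiv), −78 °C; separately BaI2, lithium biphenylide (from Li and biphenyl), THF, rt, then 22 (2 equiv), −78 °C; triflate solution added to the allylbarium, −78 °C, 1 h
Reagents that add atoms: none
Why: Proposed new method: α-selective, geometry-retentive SN2 alkylation of an allylbarium chloride with a primary 2,3-epoxy triflate, reasoned from the facts that allylbarium reagents are σ-bound at the less substituted terminus, do not undergo E/Z or 1,3-metallotropic scrambling below −70 °C and attack electrophiles through the α-carbon, so open SN2 displacement of the very reactive primary triflate (rather than opening of the hindered trisubstituted epoxide) should form the C12–C13 bond with the 14E olefin and all five stereocentres untouched, the closest known reactions being the α,α′-selective barium-mediated allyl–allyl halide cross-coupling and the copper-catalysed alkylation of epoxy triflates or tosylates with Grignard reagents.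

**Compound list**
1 | (E)-2-methylbut-2-en-1-ol | C/C=C(\C)CO | starting material
2 | (E)-1-chloro-2-methylbut-2-ene | C/C=C(\C)CCl | intermediate
3 | (4-bromobut-1-yn-1-yl)trimethylsilane | C[Si](C)(C)C#CCCBr | starting material
4 | [4-(trimethylsilyl)but-3-yn-1-yl]magnesium bromide | C[Si](C)(C)C#CCC[Mg]Br | intermediate
5 | trimethyl[(5R)-5,6-dimethylhept-6-en-1-yn-1-yl]silane | C=C(C)[C@H](C)CCC#C[Si](C)(C)C | intermediate
6 | (3R)-2,3-dimethylhept-1-en-6-yne | C=C(C)[C@H](C)CCC#C | intermediate
7 | (E)-but-2-en-1-ol | C/C=C/CO | starting material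
8 | diethyl (E)-but-2-en-1-yl phosphate | C/C=C/COP(=O)(OCC)OCC | intermediate
9 | [(5R)-5,6-dimethylhepta-1,6-dien-2-yl]bis(2-methylpropyl)alumane | C=C(C)[C@H](C)CCC(=C)[Al](CC(C)C)CC(C)C | intermediate
10 | (3R,7R)-2,3,7-trimethyl-6-methylidenenona-1,8-diene | C=C(C)[C@H](C)CCC(=C)[C@H](C)C=C | intermediate
11 | but-2-yn-1-ol | CC#CCO | starting material
12 | sodium 2,2-bis(2-methoxyethoxy)-3-methyl-2,5-dihydro-1,2-oxaaluminol-2-uide | CC1=CCO[Al-]1(OCCOC)OCCOC.[Na+] | intermediate
13 | (Z)-3-iodobut-2-en-1-ol | C/C(I)=C/CO | intermediate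
14 | [(3R,7R)-3,7,8-trimethyl-4-methylidenenon-8-en-1-yl]bis(3-methylbutan-2-yl)borane | C=C(C)[C@H](C)CCC(=C)[C@H](C)CCB(C(C)C(C)C)C(C)C(C)C | intermediate
15 | (2Z,6R,10R)-3,6,10,11-tetramethyl-7-methylidenedodeca-2,11-dien-1-ol | C=C(C)[C@H](C)CCC(=C)[C@H](C)CC/C(C)=C\CO | intermediate
16 | [(2R,3S)-3-methyl-3-[(3R,7R)-3,7,8-trimethyl-4-methylidenenon-8-en-1-yl]oxiran-2-yl]methanol | C=C(C)[C@H](C)CCC(=C)[C@H](C)CC[C@]1(C)O[C@@H]1CO | intermediate
17 | (2E,6E)-3,7,11-trimethyldodeca-2,6,10-trien-1-yl acetate ((2E,6E)-farnesyl acetate) | CC(=O)OC/C=C(\C)CC/C=C(\C)CCC=C(C)C | starting material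
18 | (2E,6E,10E)-12-hydroxy-3,7,11-trimethyldodeca-2,6,10-trien-1-yl acetate | CC(=O)OC/C=C(\C)CC/C=C(\C)CC/C=C(\C)CO | intermediate
19 | (2E,6E,10E)-12-chloro-3,7,11-trimethyldodeca-2,6,10-trien-1-yl acetate | CC(=O)OC/C=C(\C)CC/C=C(\C)CC/C=C(\C)CCl | intermediate
20 | (2E,6E,10S)-3,7,10,11-tetramethyldodeca-2,6,11-trien-1-yl acetate | CC(=O)OC/C=C(\C)CC/C=C(\C)CC[C@H](C)C(=C)C | intermediate
21 | (2E,6E,10S)-3,7,10,11-tetramethyldodeca-2,6,11-trien-1-ol | OC/C=C(\C)CC/C=C(\C)CC[C@H](C)C(=C)C | intermediate
22 | (3S,6E,10E)-12-chloro-2,3,6,10-tetramethyldodeca-1,6,10-triene | ClC/C=C(\C)CC/C=C(\C)CC[C@H](C)C(=C)C | intermediate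
23 | lithium [(2R,3S)-3-methyl-3-[(3R,7R)-3,7,8-trimethyl-4-methylidenenon-8-en-1-yl]oxiran-2-yl]methanolate | C=C(C)[C@H](C)CCC(=C)[C@H](C)CC[C@]1(C)O[C@@H]1CO[Li] | intermediate
24 | [(2R,3S)-3-methyl-3-[(3R,7R)-3,7,8-trimethyl-4-methylidenenon-8-en-1-yl]oxiran-2-yl]methyl trifluoromethanesulfonate | C=C(C)[C@H](C)CCC(=C)[C@H](C)CC[C@]1(C)O[C@@H]1COS(=O)(=O)C(F)(F)F | intermediate
25 | chlorido[(2E,6E,10S)-3,7,10,11-tetramethyldodeca-2,6,11-trien-1-yl]barium | Cl[Ba]C/C=C(\C)CC/C=C(\C)CC[C@H](C)C(=C)C | intermediate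
26 | (2S,3R)-2-methyl-3-[(3E,7E,11S)-4,8,11,12-tetramethyltrideca-3,7,12-trien-1-yl]-2-[(3R,7R)-3,7,8-trimethyl-4-methylidenenon-8-en-1-yl]oxirane | C=C(C)[C@H](C)CCC(=C)[C@H](C)CC[C@]1(C)O[C@@H]1CC/C=C(\C)CC/C=C(\C)CC[C@H](C)C(=C)C | target

**Step count and risks**

Total step count: 12. Longest linear sequence: 6 steps (steps 1, 2, 4, 6, 7, 12, from compound 1); the right-half arm is 5 steps (8–12).

Three steps most likely to fail:

Step 12 (proposed new step). Risks are γ-attack or loss of E geometry at the allyl unit, attack on the epoxide, and decomposition of the epoxy triflate. The fallback uses known sulfone chemistry; it sets out from chloride 22 (with triflate 24 generated from 16 as in step 12) and returns to the route at target 26. Chloride 22 is treated with NaSO2Ph in DMF to give the allylic sulfone [(2E,6E,10S)-3,7,10,11-tetramethyldodeca-2,6,11-trien-1-yl]sulfonylbenzene F1. Its α-sulfonyl carbanion (n-BuLi, THF, −78 °C) is alkylated exclusively at the α-carbon by triflate 24 to give (2S,3R)-3-[(3E,7E,11S)-2-(benzenesulfonyl)-4,8,11,12-tetramethyltrideca-3,7,12-trien-1-yl]-2-methyl-2-[(3R,7R)-3,7,8-trimethyl-4-methylidenenon-8-en-1-yl]oxirane F2 (both epimers at the sulfone carbon). Reductive desulfonylation with buffered sodium amalgam (Na(Hg), Na2HPO4, MeOH/THF, −20 °C), which leaves the epoxide intact, gives 26.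

Step 6. Risks are hydroboration of the 1,1-disubstituted olefins and sluggish transfer of the primary alkyl group from the disiamylborane. The fallback sets out from triene 10 and returns at allylic alcohol 15. Rhodium-catalysed hydroboration with catecholborane (Rh(PPh3)3Cl, THF, then NaOH/H2O2), which is strongly selective for monosubstituted olefins, gives (3R,7R)-3,7,8-trimethyl-4-methylidenenon-8-en-1-ol F3. I2/PPh3/imidazole converts it into (3R,7R)-9-iodo-2,3,7-trimethyl-6-methylidenenon-1-ene F4. Iodine–lithium exchange (t-BuLi, Et2O, −78 °C), capture with B-methoxy-9-borabicyclo[3.3.1]nonane and coupling of the resulting borinate with 13 (Pd(dppf)Cl2, aq K3PO4, DMF, rt) gives 15.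

Step 10. Methylmagnesium bromide is the least selective Grignard reagent in this ligand class, and the substrate is an aliphatic β,γ-disubstituted chloride carrying an ester, so the ee at C22 may be too low. The fallback replaces catalytic SN2′ methylation by a stereospecific epoxide opening; it sets out from allylic alcohol 18 and returns at acetate 20 (then methanolysis to 21 as in step 10). Sharpless epoxidation of 18 (Ti(OiPr)4, D-(−)-diethyl tartrate, t-BuOOH, −20 °C) gives (2E,6E)-9-[(2R,3R)-3-(hydroxymethyl)-3-methyloxiran-2-yl]-3,7-dimethylnona-2,6-dien-1-yl acetate F5. Me3Al (hexane/CH2Cl2, 0 °C) opens the epoxide at the secondary carbon with inversion to give (2E,6E,10S,11S)-11,12-dihydroxy-3,7,10,11-tetramethyldodeca-2,6-dien-1-yl acetate F6. NaIO4 (THF/H2O) cleaves the diol to (2E,6E,10S)-3,7,10-trimethyl-11-oxododeca-2,6-dien-1-yl acetate F7. Wittig methylenation (Ph3PCH3Br, KN(SiMe3)2, THF, −78 to 0 °C, to limit epimerisation) gives 20.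

**Further compounds**
F1 | step 12 | [(2E,6E,10S)-3,7,10,11-tetramethyldodeca-2,6,11-trien-1-yl]sulfonylbenzene | O=S(=O)(C/C=C(\C)CC/C=C(\C)CC[C@H](C)C(=C)C)c1ccccc1
F2 | step 12 | (2S,3R)-3-[(3E,7E,11S)-2-(benzenesulfonyl)-4,8,11,12-tetramethyltrideca-3,7,12-trien-1-yl]-2-methyl-2-[(3R,7R)-3,7,8-trimethyl-4-methylidenenon-8-en-1-yl]oxirane | C=C(C)[C@H](C)CCC(=C)[C@H](C)CC[C@]1(C)O[C@@H]1CC(S(=O)(=O)c1ccccc1)/C=C(\C)CC/C=C(\C)CC[C@H](C)C(=C)C
F3 | step 6 | (3R,7R)-3,7,8-trimethyl-4-methylidenenon-8-en-1-ol | C=C(C)[C@H](C)CCC(=C)[C@H](C)CCO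
F4 | step 6 | (3R,7R)-9-iodo-2,3,7-trimethyl-6-methylidenenon-1-ene | C=C(C)[C@H](C)CCC(=C)[C@H](C)CCI
F5 | step 10 | (2E,6E)-9-[(2R,3R)-3-(hydroxymethyl)-3-methyloxiran-2-yl]-3,7-dimethylnona-2,6-dien-1-yl acetate | CC(=O)OC/C=C(\C)CC/C=C(\C)CC[C@H]1O[C@]1(C)CO
F6 | step 10 | (2E,6E,10S,11S)-11,12-dihydroxy-3,7,10,11-tetramethyldodeca-2,6-dien-1-yl acetate | CC(=O)OC/C=C(\C)CC/C=C(\C)CC[C@H](C)[C@](C)(O)CO
F7 | step 10 | (2E,6E,10S)-3,7,10-trimethyl-11-oxododeca-2,6-dien-1-yl acetate | CC(=O)OC/C=C(\C)CC/C=C(\C)CC[C@H](C)C(C)=O
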